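1. Numbering follows the chamigrane skeleton (ring B = C1–C5, spiro C6, ring A = C7–C11); the target is (2S,3S,6S,10R)-2,10-dibromo-3-chloro-α-chamigrene. Ring A is opened at C7=C8 by ring-closing metathesis; this works because C7=C8 is the only C=C of the molecule, sits in a six-membered ring, and is flanked by the contiguous quaternary carbons C6 and C11, so an isopropenyl group on C6 and a but-3-enyl end on C10 form a pre-folded 1,7-diene.
2. Before C7 becomes olefinic it is a carboxyl group: it stands 1,4 to C3 across ring B, so bromolactonisation to a 2-oxabicyclo[2.2.2]octan-3-one fixes Br on C2 anti to O on C3, and both relative to C6. The temporary lactone C–O bond is later exchanged for C3–Cl with retention (bromine participation) and the bridge is removed.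
3. Ring B and C6 come from a catalytic enantioselective Diels–Alder reaction of isoprene with an α-(tert-alkyl)acrolein that already holds the C6–C11 bond. C10–Br is set by catalyst-controlled α-bromination of an aldehyde, and C8 by a triflate/vinyl coupling.
4. Order of ring formation: ring B (step 3), temporary lactone bridge (step 5, opened in step 11), ring A (step 14, monocycle to spirocycle).

Key step: step 14

Remark: the descriptors of intermediates change with substituent priorities although the spatial arrangement at C2, C3, C6 and C10 is kept from the step that sets it.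

Step 1
Reactants: 1 methyl 3,3-dimethylpent-4-enoate
Product: 2 3,3-dimethylpent-4-enal
Conditions: i-Bu2AlH (1.05 equiv), CH2Cl2, −78 °C; aq. KNaC4H4O6
Reagents that add atoms: none
Why: Partial reduction of a methyl ester by i-Bu2AlH at −78 °C stops at the aluminium hemiacetal, which gives the aldehyde only on work-up (ester-to-aldehyde half-reduction), and no stereocenter is involved.

Step 2
Reactants: 2 3,3-dimethylpent-4-enal
Product: 3 2-(2-methylbut-3-en-2-yl)prop-2-enal
Conditions: 37% aq. CH2O, pyrrolidine (10 mol%), EtCO2H (10 mol%), i-PrOH, 45 °C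
Reagents that add atoms: formaldehyde, C=O
Why: Amine-catalysed Mannich condensation and loss of the amine (organocatalytic α-methylenation of an aldehyde) is reliable for α-CH2 aldehydes, including neopentyl-type ones, and makes C6 the dienophile carbon with the C6–C11 bond already in place.

Step 3
Reactants: 3 2-(2-methylbut-3-en-2-yl)prop-2-enal; 4 isoprene
Product: 5 (1R)-4-methyl-1-(2-methylbut-3-en-2-yl)cyclohex-3-ene-1-carbaldehyde
Conditions: 4 (5 equiv), (R)-o-tolyl-oxazaborolidine from (R)-α,α-diphenylprolinol (20 mol%), Tf2NH (18 mol%), CH2Cl2, −78 → −40 °C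
Reagents that add atoms: none
Why: Chiral-oxazaborolidinium-catalysed Diels–Alder reaction of a 2-substituted acrolein: the orbital coefficients (C1 of isoprene, β-carbon of the enal) give the 1,4 ("para") adduct, and the boron-bound s-trans enal, held by the formyl C–H···O contact and covered on one face by a catalyst phenyl group while its bulky α-substituent points away, should be attacked on the Re face of its α-carbon, which sets C6 (1R in 5) under catalyst control.

Step 4
Reactants: 5 (1R)-4-methyl-1-(2-methylbut-3-en-2-yl)cyclohex-3-ene-1-carbaldehyde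
Product: 6 (1R)-4-methyl-1-(2-methylbut-3-en-2-yl)cyclohex-3-ene-1-carboxylic acid
Conditions: NaClO2, NaH2PO4, 2-methylbut-2-ene, t-BuOH/H2O, 0 °C → rt
Reagents that add atoms: sodium chlorite, [Na+].[O-]Cl=O
Why: Chlorite (Pinnick) oxidation converts the neopentyl aldehyde to the acid without touching the olefins, the hypochlorite by-product being scavenged by 2-methylbut-2-ene, and C6 is unaffected.

Step 5
Reactants: 6 (1R)-4-methyl-1-(2-methylbut-3-en-2-yl)cyclohex-3-ene-1-carboxylic acid
Product: 7 (1S,4R,6S)-6-bromo-1-methyl-4-(2-methylbut-3-en-2-yl)-2-oxabicyclo[2.2.2]octan-3-one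
Conditions: NBS (1.05 equiv), CH2Cl2, 0 °C, dark
Reagents that add atoms: N-bromosuccinimide, O=C1CCC(=O)N1Br
Why: Bromolactonisation: NBS forms the bromonium ion on the electron-rich trisubstituted ring olefin (the neopentyl vinyl group is far less nucleophilic), and only the bromonium ion anti to the carboxyl can be opened by it, at the tertiary carbon C3 (Markovnikov, boat-like 1,4-bridging as in the halocyclisation of 4-methylcyclohex-3-enyl carbinols), so O on C3 is cis to C7 and Br on C2 is anti to O and hence cis to C11, which sets C2 and C3 from C6.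

Step 6
Reactants: 7 (1S,4R,6S)-6-bromo-1-methyl-4-(2-methylbut-3-en-2-yl)-2-oxabicyclo[2.2.2]octan-3-one
Product: 9 (1S,4R,6S)-6-bromo-4-(4-hydroxy-2-methylbutan-2-yl)-1-methyl-2-oxabicyclo[2.2.2]octan-3-one, via B-alkyl-9-BBN adduct 8 (not isolated)
Conditions: 9-BBN, THF, 0 °C → rt; then 30% H2O2, aq. NaOAc, 0 °C → rt
Reagents that add atoms: 9-borabicyclo[3.3.1]nonane (boron in 8 only), [BH]1C2CCCC1CCC2; hydrogen peroxide, OO
Why: Hydroboration of the monosubstituted olefin with 9-BBN places boron on the terminal carbon C9 for steric reasons, and buffered oxidation of the C–B bond gives the primary alcohol with the lactone and the secondary bromide intact (hydroboration–oxidation).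

Step 7
Reactants: 9 (1S,4R,6S)-6-bromo-4-(4-hydroxy-2-methylbutan-2-yl)-1-methyl-2-oxabicyclo[2.2.2]octan-3-one
Product: 10 3-[(1S,4R,6S)-6-bromo-1-methyl-3-oxo-2-oxabicyclo[2.2.2]octan-4-yl]-3-methylbutanal
Conditions: Dess–Martin periodinane, CH2Cl2, 0 °C → rt
Reagents that add atoms: none
Why: Dess–Martin oxidation takes the primary alcohol to the aldehyde under neutral conditions without over-oxidation, and no stereocenter is at risk.

Step 8
Reactants: 10 3-[(1S,4R,6S)-6-bromo-1-methyl-3-oxo-2-oxabicyclo[2.2.2]octan-4-yl]-3-methylbutanal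
Product: 12 (1S,4R,6S)-6-bromo-4-[(3S)-3-bromo-4-hydroxy-2-methylbutan-2-yl]-1-methyl-2-oxabicyclo[2.2.2]octan-3-one, via α-bromo aldehyde 11 (not isolated)
Conditions: (S)-α,α-diphenylprolinol trimethylsilyl ether (10 mol%), NBS (1.05 equiv, slow addition), HFIP, 0 °C; then MeOH, NaBH4, −20 °C
Reagents that add atoms: N-bromosuccinimide, O=C1CCC(=O)N1Br
Why: Enamine-catalysed electrophilic α-bromination: the (S)-diarylprolinol silyl ether forms the E-enamine and shields one of its faces, so bromine should enter on the open Si face of C10 under catalyst control (2S in 11, 3S in 12, the spatial arrangement of 10R in the target), and immediate NaBH4 reduction turns the configurationally labile α-bromo aldehyde into the stable bromohydrin.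

Step 9
Reactants: 12 (1S,4R,6S)-6-bromo-4-[(3S)-3-bromo-4-hydroxy-2-methylbutan-2-yl]-1-methyl-2-oxabicyclo[2.2.2]octan-3-one
Product: 13 (2S)-2-bromo-3-[(1S,4R,6S)-6-bromo-1-methyl-3-oxo-2-oxabicyclo[2.2.2]octan-4-yl]-3-methylbutyl trifluoromethanesulfonate
Conditions: Tf2O, 2,6-lutidine, CH2Cl2, −78 °C
Reagents that add atoms: trifluoromethanesulfonic anhydride, O=S(=O)(OS(=O)(=O)C(F)(F)F)C(F)(F)F
Why: O-Sulfonylation of the primary alcohol with Tf2O and a hindered pyridine base at −78 °C gives the alkyl triflate before the neighbouring bromine can displace it, and C10 is untouched.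

Step 10
Reactants: 13 (2S)-2-bromo-3-[(1S,4R,6S)-6-bromo-1-methyl-3-oxo-2-oxabicyclo[2.2.2]octan-4-yl]-3-methylbutyl trifluoromethanesulfonate
Product: 14 (1S,4R,6S)-6-bromo-4-[(3R)-3-bromo-2-methylhex-5-en-2-yl]-1-methyl-2-oxabicyclo[2.2.2]octan-3-one
Conditions: CH2=CHMgBr (1.5 equiv), CuBr·SMe2 (10 mol%), THF, −78 → −40 °C
Reagents that add atoms: vinylmagnesium bromide, C=C[Mg]Br
Why: Copper-catalysed SN2 coupling of a primary alkyl triflate with a Grignard reagent runs at −78 °C, where the neopentyl secondary bromides and the hindered lactone are inert, and installs C8 with the terminal olefin without touching C10.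

Step 11
Reactants: 14 (1S,4R,6S)-6-bromo-4-[(3R)-3-bromo-2-methylhex-5-en-2-yl]-1-methyl-2-oxabicyclo[2.2.2]octan-3-one
Product: 15 (1R,3S,4S)-3-bromo-1-[(3R)-3-bromo-2-methylhex-5-en-2-yl]-4-chloro-4-methylcyclohexane-1-carbonyl chloride
Conditions: SOCl2 (5 equiv), ZnCl2 (10 mol%), CH2Cl2, 35 °C
Reagents that add atoms: thionyl chloride, ClS(Cl)=O
Why: Alkyl–oxygen cleavage of a lactone by SOCl2 with ZnCl2 (the reaction type that turns γ-butyrolactone into 4-chlorobutanoyl chloride): the tertiary C3–O bond ionises with anchimeric assistance from the anti bromine on C2 and chloride collapses onto C3 from the face just vacated by the carboxylate, so C3–Cl should form with retention (anti to Br, cis to C7) while the carboxyl is trapped as the acid chloride and cannot relactonise.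

Step 12
Reactants: 15 (1R,3S,4S)-3-bromo-1-[(3R)-3-bromo-2-methylhex-5-en-2-yl]-4-chloro-4-methylcyclohexane-1-carbonyl chloride
Product: 16 1-[(1R,3S,4S)-3-bromo-1-[(3R)-3-bromo-2-methylhex-5-en-2-yl]-4-chloro-4-methylcyclohexyl]ethan-1-one
Conditions: Me2CuLi (1.2 equiv, from MeLi and CuI), Et2O, −78 °C
Reagents that add atoms: lithium dimethylcuprate, [Li+].C[Cu-]C
Why: Acylation of a Gilman cuprate by an acid chloride gives the methyl ketone and stops there, and at −78 °C the cuprate does not attack the secondary bromides or the tertiary chloride.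

Step 13
Reactants: 16 1-[(1R,3S,4S)-3-bromo-1-[(3R)-3-bromo-2-methylhex-5-en-2-yl]-4-chloro-4-methylcyclohexyl]ethan-1-one
Product: 17 (1S,2S,4S)-2-bromo-4-[(3R)-3-bromo-2-methylhex-5-en-2-yl]-1-chloro-1-methyl-4-(prop-1-en-2-yl)cyclohexane
Conditions: Tebbe reagent Cp2Ti(μ-Cl)(μ-CH2)AlMe2 (1.5 equiv), pyridine (cat.), THF–toluene, −40 → 0 °C
Reagents that add atoms: Tebbe reagent, C[Al-]1(C)C[Ti](C2C=CC=C2)(C2C=CC=C2)[Cl+]1
Why: Methylenation with the non-basic titanium methylidene (Tebbe olefination) works on hindered, enolisable ketones where phosphorus ylides fail, and it avoids dehydrohalogenation of the tertiary chloride and the secondary bromides.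

Step 14
Reactants: 17 (1S,2S,4S)-2-bromo-4-[(3R)-3-bromo-2-methylhex-5-en-2-yl]-1-chloro-1-methyl-4-(prop-1-en-2-yl)cyclohexane
Product: 18 (4R,6S,8S,9S)-4,8-dibromo-9-chloro-1,5,5,9-tetramethylspiro[5.5]undec-1-ene
Conditions: second-generation Hoveyda–Grubbs catalyst RuCl2(=CH-C6H4-2-O-i-Pr)(H2IMes) (5 mol%), toluene (0.005 M), 60 °C, argon sparge
Reagents that add atoms: none
Why: Ring-closing olefin metathesis: the ruthenium alkylidene loads onto the unhindered monosubstituted olefin at C8 and then engages the 1,1-disubstituted isopropenyl group on C6 through a ruthenacyclobutane, releasing ethylene and forming the C7=C8 bond. The closest known reaction type is the ruthenium-catalysed closure of tri- and tetrasubstituted cyclohexenes beside quaternary carbons, including spiro[5.5]undecenes of the chamigrene family. Ring A closes as a six-membered ring from a 1,7-diene, the only ring size the two olefins of 17 can give, and the contiguous quaternary carbons C6 and C11 hold the chain ends together (gem-dialkyl effect), which favours cyclisation over oligomerisation at high dilution. No stereocenter is created: C2, C3, C6 and C10 are carried in unchanged and the endocyclic olefin can only be cis. The step needs chemoselectivity for the two terminal olefins beside two secondary bromides and a tertiary chloride, which ruthenium carbenes tolerate, and it needs the hindered closure to outrun catalyst decay, which the monosubstituted initiation site and removal of ethylene should secure.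

Compound list
1 | methyl 3,3-dimethylpent-4-enoate | COC(=O)CC(C)(C)C=C | starting material
2 | 3,3-dimethylpent-4-enal | O=CCC(C)(C)C=C | intermediate
3 | 2-(2-methylbut-3-en-2-yl)prop-2-enal | C=C(C=O)C(C)(C)C=C | intermediate
4 | isoprene (2-methylbuta-1,3-diene) | C=CC(C)=C | starting material
5 | (1R)-4-methyl-1-(2-methylbut-3-en-2-yl)cyclohex-3-ene-1-carbaldehyde | C=CC(C)(C)[C@]1(C=O)CC=C(C)CC1 | intermediate
6 | (1R)-4-methyl-1-(2-methylbut-3-en-2-yl)cyclohex-3-ene-1-carboxylic acid | C=CC(C)(C)[C@]1(C(=O)O)CC=C(C)CC1 | intermediate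
7 | (1S,4R,6S)-6-bromo-1-methyl-4-(2-methylbut-3-en-2-yl)-2-oxabicyclo[2.2.2]octan-3-one | C=CC(C)(C)[C@]12CC[C@](C)(OC1=O)[C@@H](Br)C2 | intermediate
8 | (1S,4R,6S)-4-[4-(9-borabicyclo[3.3.1]nonan-9-yl)-2-methylbutan-2-yl]-6-bromo-1-methyl-2-oxabicyclo[2.2.2]octan-3-one | B1(C2CCCC1CCC2)CCC(C)(C)[C@]34CC[C@](C)(OC3=O)[C@@H](Br)C4 | intermediate (not isolated)
9 | (1S,4R,6S)-6-bromo-4-(4-hydroxy-2-methylbutan-2-yl)-1-methyl-2-oxabicyclo[2.2.2]octan-3-one | OCCC(C)(C)[C@]12CC[C@](C)(OC1=O)[C@@H](Br)C2 | intermediate
10 | 3-[(1S,4R,6S)-6-bromo-1-methyl-3-oxo-2-oxabicyclo[2.2.2]octan-4-yl]-3-methylbutanal | O=CCC(C)(C)[C@]12CC[C@](C)(OC1=O)[C@@H](Br)C2 | intermediate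
11 | (2S)-2-bromo-3-[(1S,4R,6S)-6-bromo-1-methyl-3-oxo-2-oxabicyclo[2.2.2]octan-4-yl]-3-methylbutanal | O=C[C@@H](Br)C(C)(C)[C@]12CC[C@](C)(OC1=O)[C@@H](Br)C2 | intermediate (not isolated)
12 | (1S,4R,6S)-6-bromo-4-[(3S)-3-bromo-4-hydroxy-2-methylbutan-2-yl]-1-methyl-2-oxabicyclo[2.2.2]octan-3-one | OC[C@@H](Br)C(C)(C)[C@]12CC[C@](C)(OC1=O)[C@@H](Br)C2 | intermediate
13 | (2S)-2-bromo-3-[(1S,4R,6S)-6-bromo-1-methyl-3-oxo-2-oxabicyclo[2.2.2]octan-4-yl]-3-methylbutyl trifluoromethanesulfonate | O=S(=O)(OC[C@@H](Br)C(C)(C)[C@]12CC[C@](C)(OC1=O)[C@@H](Br)C2)C(F)(F)F | intermediate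
14 | (1S,4R,6S)-6-bromo-4-[(3R)-3-bromo-2-methylhex-5-en-2-yl]-1-methyl-2-oxabicyclo[2.2.2]octan-3-one | C=CC[C@@H](Br)C(C)(C)[C@]12CC[C@](C)(OC1=O)[C@@H](Br)C2 | intermediate
15 | (1R,3S,4S)-3-bromo-1-[(3R)-3-bromo-2-methylhex-5-en-2-yl]-4-chloro-4-methylcyclohexane-1-carbonyl chloride | C=CC[C@@H](Br)C(C)(C)[C@@]1(C(Cl)=O)CC[C@](C)(Cl)[C@@H](Br)C1 | intermediate
16 | 1-[(1R,3S,4S)-3-bromo-1-[(3R)-3-bromo-2-methylhex-5-en-2-yl]-4-chloro-4-methylcyclohexyl]ethan-1-one | C=CC[C@@H](Br)C(C)(C)[C@@]1(C(C)=O)CC[C@](C)(Cl)[C@@H](Br)C1 | intermediate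
17 | (1S,2S,4S)-2-bromo-4-[(3R)-3-bromo-2-methylhex-5-en-2-yl]-1-chloro-1-methyl-4-(prop-1-en-2-yl)cyclohexane | C=CC[C@@H](Br)C(C)(C)[C@@]1(C(C)=C)CC[C@](C)(Cl)[C@@H](Br)C1 | intermediate
18 | (4R,6S,8S,9S)-4,8-dibromo-9-chloro-1,5,5,9-tetramethylspiro[5.5]undec-1-ene, i.e. (2S,3S,6S,10R)-2,10-dibromo-3-chloro-α-chamigrene | CC1=CC[C@@H](Br)C(C)(C)[C@]12CC[C@](C)(Cl)[C@@H](Br)C2 | target

Total step count: 14. Longest linear sequence: 14 steps (1 to 18).

Steps most likely to fail

Step 3. The α-tert-alkyl enal may bind the oxazaborolidinium ion weakly or in a twisted geometry, so that turnover is slow and an unselective background cycloaddition erodes the enantiomeric purity at C6. The fallback replaces asymmetric catalysis by resolution; it sets out from 3 (with 4) and comes back at 6. A Diels–Alder reaction promoted by Me2AlCl (CH2Cl2, −78 → −20 °C) should give the racemic aldehyde F1, and chlorite oxidation as in step 4 should give the racemic acid F2. Fractional crystallisation with (S)-1-phenylethylamine should give the (S)-1-phenylethylammonium salt of the (1R)-acid F3, taken from the crystals or, if it is the more soluble salt, from the liquor after the other salt has been removed. Acidification with aq. HCl and extraction returns 6.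

Step 8. Enamine formation at the congested neopentyl aldehyde may be slow, the amine catalyst may be consumed by N-bromination, and the α-bromo aldehyde 11 may epimerise before it is reduced; each of these lowers the selectivity at C10. The fallback replaces organocatalysis by auxiliary control; it sets out from 10 and comes back at 12. Chlorite oxidation of 10 should give the butanoic acid F4. Activation as the mixed anhydride (t-BuCOCl, Et3N) and reaction with lithiated (S)-4-benzyl-1,3-oxazolidin-2-one should give the N-acyl oxazolidinone F5. Enolisation with Bu2BOTf and i-Pr2NEt followed by NBS should give the (2S)-bromo imide F6, bromine entering anti to the benzyl group of the chelated Z-enolate. Reduction with LiBH4 (Et2O, 1 equiv MeOH, 0 °C) releases the auxiliary and returns 12.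

Step 11. The bromonium or β-bromo carbocation formed on C–O ionisation may partition: chloride may attack C2 with migration of bromine to C3, a proton may be lost to give allylic bromides, or Br+ may be transferred to chloride and re-added without facial control. The fallback cleaves the acyl–oxygen bond first and then relies on internal return; it sets out from 14 and comes back at 16, bypassing 15. MeLi (1.05 equiv, THF, −78 °C) should add once to the lactone carbonyl, and the hemiketal should open on work-up to the tertiary-alcohol methyl ketone F7 (in equilibrium with its bridged lactol). SOCl2 in Et2O at −20 °C should then convert the C3 alcohol through its chlorosulfite into the chloride with retention (SNi, the anti bromine blocking the other face), which gives 16.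

Further compounds
F1 | step 3 | rac-4-methyl-1-(2-methylbut-3-en-2-yl)cyclohex-3-ene-1-carbaldehyde | C=CC(C)(C)C1(C=O)CC=C(C)CC1
F2 | step 3 | rac-4-methyl-1-(2-methylbut-3-en-2-yl)cyclohex-3-ene-1-carboxylic acid | C=CC(C)(C)C1(C(=O)O)CC=C(C)CC1
F3 | step 3 | (S)-1-phenylethylammonium (1R)-4-methyl-1-(2-methylbut-3-en-2-yl)cyclohex-3-ene-1-carboxylate | C=CC(C)(C)[C@]1(C(=O)[O-])CC=C(C)CC1.C[C@H]([NH3+])c1ccccc1
F4 | step 8 | 3-[(1S,4R,6S)-6-bromo-1-methyl-3-oxo-2-oxabicyclo[2.2.2]octan-4-yl]-3-methylbutanoic acid | OC(=O)CC(C)(C)[C@]12CC[C@](C)(OC1=O)[C@@H](Br)C2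
F5 | step 8 | (4S)-4-benzyl-3-{3-[(1S,4R,6S)-6-bromo-1-methyl-3-oxo-2-oxabicyclo[2.2.2]octan-4-yl]-3-methylbutanoyl}-1,3-oxazolidin-2-one | O=C(CC(C)(C)[C@]12CC[C@](C)(OC1=O)[C@@H](Br)C2)N3[C@@H](Cc4ccccc4)COC3=O
F6 | step 8 | (4S)-4-benzyl-3-{(2S)-2-bromo-3-[(1S,4R,6S)-6-bromo-1-methyl-3-oxo-2-oxabicyclo[2.2.2]octan-4-yl]-3-methylbutanoyl}-1,3-oxazolidin-2-one | O=C([C@@H](Br)C(C)(C)[C@]12CC[C@](C)(OC1=O)[C@@H](Br)C2)N3[C@@H](Cc4ccccc4)COC3=O
F7 | step 11 | 1-[(1R,3S,4S)-3-bromo-1-[(3R)-3-bromo-2-methylhex-5-en-2-yl]-4-hydroxy-4-methylcyclohexyl]ethan-1-one | C=CC[C@@H](Br)C(C)(C)[C@@]1(C(C)=O)CC[C@](C)(O)[C@@H](Br)C1
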